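Repeat the run with your eye on one ratio: the pull of the starting material on the intermediate against the intermediate's other exits.

in all of them: starting material 0.30 M; first nucleophile 0.600 M; time 10 min
- Friday's: second nucleophile 0.300 M; everything together at the start at −15 °C, warmed to 25 °C at 2.0 min
- Thursday's: second nucleophile 0.300 M (fed, over 2.0 min); all else is in the flask from the start; the feed brings no volume worth counting; temperature 25 °C
- Sunday's: second nucleophile 0.300 M (fed, over 2.0 min); the addition at −15 °C, then warmed to 25 °C; the feed brings no volume worth counting
- Monday's: second nucleophile 0.300 M; everything together at the start; temperature 25 °C

* the flask with the highest amount of side product, in percent of the starting material charged ("all alike" if they lie within 1.5 percentage points) (Friday's / Thursday's / Sunday's / Monday's / all alike)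
* final side product, as a percentage of the starting material charged, in Friday's
* final side product, as a percentage of the starting material charged, in Thursday's
* final side product, as a percentage of the starting material charged, in Sunday's
* final side product, as a percentage of the starting material charged, in Monday's

- in percentages every species weighs as the starting material in it: one side product counts as two
- constants are those at 25 °C; use the activation energies and enthalpies for any other temperature

    first nucleophile + intermediate → target (k1 = 0.46 /M/s, Ea1 = 37.0 kJ/mol)
    starting material → intermediate (k2 = 0.021 /s, Ea2 = 73.0 kJ/mol)
    intermediate → solvolysis product (k3 = 0.17 /s, Ea3 = 71.0 kJ/mol)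
    target ⇌ isomer of the product (K4 = 23, k4 = 0.037 /s, Ea4 = 72.0 kJ/mol, ΔH4 = −52.0 kJ/mol)
    starting material + intermediate → side product (k5 = 0.42 /M/s, Ea5 = 53.0 kJ/mol)
    second nucleophile + intermediate → other capture product (k6 = 0.082 /M/s, Ea6 = 61.0 kJ/mol)
    (constants at 25 °C)

Does time matter? Count half-lives. At 25 °C the ionisation step, taken by itself, halves [starting material] in 0.55 min, so Monday's 10 min holds 18.2 of them. The question is how the charge divides, not how far it gets.

And the intermediate? At 25 °C and the charged amounts, solvolysis and the two nucleophiles together remove it with a pseudo-first-order constant of 0.471 /s. That gives a lifetime of 2.12 s, far shorter than the 33.0 s half-life of the starting material. So it leaves about as fast as it forms.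

Then what is one intermediate's fate? It depends on the crowding ratio a, which is k5[starting material] divided by that exit constant. At the charge, a is 0.268, and a/(1 + a) of the intermediate goes to side product.

But a falls as the starting material goes, and each side product eats two molecules of it. Doesn't that spoil the figure? It changes it, so integrate. Per starting material consumed, a/(1 + 2a) side product forms. Counted double, the final share is 1 − ln(1 + 2a)/(2a), with a taken at the charge. For Monday's, with both nucleophiles held at their charges, that gives 19.9%.

And Thursday's feed? It runs 2.0 min, longer than the half-life, and after that half-life it has delivered 0.0825 M of the 0.300 M. As a limiting case, striking that term from the exits for the whole of Thursday's leaves 0.446 /s, a of 0.283 and a share of 20.7%. That is 0.80 percentage points above Monday's, inside the margin. I carry no number of my own for the cold flasks.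

The forecast goes further, saying that in the cold “ionisation almost stops”. It gives 20.5% for Friday's, 21.4% for Thursday's, 20.5% for Sunday's and 20.8% for Monday's, hence all alike. Its Thursday's and Monday's figures stand above mine .

The flasks give 19.8% for Friday's, 20.7% for Thursday's, 19.8% for Sunday's and 20.1% for Monday's, so the answer is all alike. Friday's still held 97.1% of its starting material at 2.00 min, when it warmed. Now take the neighbour of Thursday's with 1.0 M of first nucleophile, again leaving the second out of the exits. The crowding ratio drops to 0.200, and the share comes to 15.9%. That neighbour ended with 16.0% side product.

The numbers come from no measurement; the rest is arithmetic.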